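**Retrosynthetic overview**
1. Last disconnection: the two chelated hydroxyls (C5–O and C5''–O). Both C–O bonds are made in one operation on 5,5''-dideoxyputraflavone by C4=O-directed peri C–H oxygenation.
2. Both A rings can therefore come from acetophenones with a single ortho-OH. This removes the 6- versus 8-linkage ambiguity and the need for protecting groups.
3. C3'–C8'' biaryl bond: borylation/Suzuki coupling of a 3'-bromoflavone (half 1) with an 8-iodoflavone (half 2).
4. Each pyranone ring (O1–C2 bond): domino aldol/oxa-Michael/dehydrogenation of an o-hydroxyacetophenone with a benzaldehyde.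
5. Order: the pyranone rings of half 1 and half 2 are made in parallel, then the biaryl bond, then the double C–O formation. All benzene rings are bought.

Assumption: the SMILES has no stereodescriptor and the molecule has no stereocentre. The 3'–8'' axis is treated as unspecified, and the compound is made as drawn (racemic about the axis as far as rotation is slow).

**Step 1**
Reactants: 1 paeonol (1-(2-hydroxy-4-methoxyphenyl)ethan-1-one); 2 3-bromo-4-hydroxybenzaldehyde
Product: 5 2-(3-bromo-4-hydroxyphenyl)-7-methoxy-4H-chromen-4-one, via bromochalcone 3 (not isolated), via bromoflavanone 4 (not isolated)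
Conditions: pyrrolidine (0.5 equiv), I2 (10 mol%), DMSO, 150 °C
Reagents that add atoms: none
Why: Amine-catalysed Claisen–Schmidt condensation gives chalcone 3, its only ortho-OH closes the pyranone by 6-endo oxa-Michael addition (O1–C2 bond) to racemic flavanone 4, and the I2/DMSO couple dehydrogenates C2–C3, which erases the transient stereocentre.

**Step 2**
Reactants: 6 2,4-dihydroxyacetophenone; 7 4-methoxybenzaldehyde (p-anisaldehyde)
Product: 10 7-hydroxy-2-(4-methoxyphenyl)-4H-chromen-4-one (pratol), via anisylchalcone 8 (not isolated), via anisylflavanone 9 (not isolated)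
Conditions: pyrrolidine (0.5 equiv), I2 (10 mol%), DMSO, 150 °C
Reagents that add atoms: none
Why: This is the same domino Claisen–Schmidt/oxa-Michael/I2–DMSO dehydrogenation; only the 2-OH of 6 is ortho to the acyl group, so the O1–C2 bond can form in one way only, the 4-OH becomes the free 7-OH, and the stereocentre of racemic 9 is erased.

**Step 3**
Reactants: 10 pratol
Product: 11 7-hydroxy-8-iodo-2-(4-methoxyphenyl)-4H-chromen-4-one
Conditions: NIS (1.05 equiv), DMF, 0 °C to rt, dark
Reagents that add atoms: N-iodosuccinimide, O=C1CCC(=O)N1I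
Why: In this electrophilic aromatic iodination of a phenol, C8 of a 7-hydroxychromone (ortho to both the 7-OH and the ring oxygen) is the most nucleophilic carbon, the same site taken in Mannich, Duff and Claisen reactions, while the anisyl ring and C3 are deactivated by the pyranone.

**Step 4**
Reactants: 5 3'-bromo-4'-hydroxy-7-methoxyflavone; 11 7-hydroxy-8-iodo-4'-methoxyflavone
Product: 13 7-hydroxy-8-[2-hydroxy-5-(7-methoxy-4-oxo-4H-chromen-2-yl)phenyl]-2-(4-methoxyphenyl)-4H-chromen-4-one (5,5''-dideoxyputraflavone), via boronate 12 (not isolated)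
Conditions: 5 (1.15 equiv), B2pin2 (1.2 equiv), PdCl2(dppf) (4 mol%), KOAc (3.5 equiv), dioxane, 90 °C; then 11 (1.0 equiv), Pd(OAc)2 (4 mol%), SPhos (8 mol%), K3PO4 (5 equiv), H2O, 95 °C
Reagents that add atoms: bis(pinacolato)diboron, CC1(C)OB(OC1(C)C)B1OC(C)(C)C(C)(C)O1 (its boryl group stands in 12 only and is lost again in 13)
Why: Miyaura borylation is followed in the same flask by Suzuki–Miyaura coupling, with boron placed on the less hindered ring B carbon (a 2,6-dioxygenated C8 boronate would protodeboronate), an aryl iodide that adds quickly to zerovalent palladium, SPhos to handle the tri-ortho-substituted biaryl, and free phenols tolerated as phenoxides in aqueous K3PO4.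

**Step 5**
Reactants: 13 5,5''-dideoxyputraflavone
Product: 16 putraflavone (7,4'''-di-O-methylamentoflavone), via bis(trifluoroacetate) 14 (not isolated), via tetrakis(trifluoroacetate) 15 (not isolated)
Conditions: [RuCl2(p-cymene)]2 (10 mol%), PhI(OCOCF3)2 (3 equiv), TFA/TFAA (3:2), 80 °C; then H2O/THF, 40 °C
Reagents that add atoms: [bis(trifluoroacetoxy)iodo]benzene, O=C(OI(OC(=O)C(F)(F)F)c1ccccc1)C(F)(F)F (gives the two new oxygen atoms); trifluoroacetic anhydride, O=C(OC(=O)C(F)(F)F)C(F)(F)F (its acyl groups stand in 14 and 15 only)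
Why: Proposed new method: a two-fold carbonyl-directed peri C–H oxygenation of an unprotected biflavone, in which TFAA first converts the two free phenols into trifluoroacetates (14) and so shields them from the trivalent-iodine oxidant, each C4=O then guides carboxylate-assisted C5–H ruthenation to a five-membered ruthenacycle of divalent ruthenium, PhI(OCOCF3)2 raises it to tetravalent ruthenium, C–O reductive elimination delivers an aryl trifluoroacetate that is non-chelating and electron-poor (so the catalyst is released for the second site and over-oxidation is blocked), and water finally cleaves all four esters of 15; C5 and C5'' are the only C–H bonds that can reach a carbonyl through a five-membered metallacycle, so site selectivity is built in; the closest known reaction type is the ruthenium-catalysed ketone-directed ortho C–H hydroxylation of aryl ketones and of simple monomeric flavones or chromones in TFA/TFAA, which has not been shown twice in one molecule, on a biflavone, or with free phenols masked in the flask.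

**Compound list**
1 | paeonol, 1-(2-hydroxy-4-methoxyphenyl)ethan-1-one | CC(=O)c1ccc(OC)cc1O | starting material
2 | 3-bromo-4-hydroxybenzaldehyde | O=Cc1ccc(O)c(Br)c1 | starting material
3 | (E)-3-(3-bromo-4-hydroxyphenyl)-1-(2-hydroxy-4-methoxyphenyl)prop-2-en-1-one (bromochalcone) | COc1ccc(C(=O)/C=C/c2ccc(O)c(Br)c2)c(O)c1 | intermediate
4 | racemic 2-(3-bromo-4-hydroxyphenyl)-7-methoxychroman-4-one (bromoflavanone) | COc1ccc2C(=O)CC(Oc2c1)c1ccc(O)c(Br)c1 | intermediate
5 | 2-(3-bromo-4-hydroxyphenyl)-7-methoxy-4H-chromen-4-one | COc1ccc2c(c1)oc(cc2=O)-c1ccc(O)c(Br)c1 | intermediate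
6 | 2,4-dihydroxyacetophenone | CC(=O)c1ccc(O)cc1O | starting material
7 | 4-methoxybenzaldehyde | COc1ccc(C=O)cc1 | starting material
8 | (E)-1-(2,4-dihydroxyphenyl)-3-(4-methoxyphenyl)prop-2-en-1-one (anisylchalcone) | COc1ccc(/C=C/C(=O)c2ccc(O)cc2O)cc1 | intermediate
9 | racemic 7-hydroxy-2-(4-methoxyphenyl)chroman-4-one (anisylflavanone) | COc1ccc(cc1)C1CC(=O)c2ccc(O)cc2O1 | intermediate
10 | 7-hydroxy-2-(4-methoxyphenyl)-4H-chromen-4-one (pratol) | COc1ccc(cc1)-c1cc(=O)c2ccc(O)cc2o1 | intermediate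
11 | 7-hydroxy-8-iodo-2-(4-methoxyphenyl)-4H-chromen-4-one | COc1ccc(cc1)-c1cc(=O)c2ccc(O)c(I)c2o1 | intermediate
12 | 2-[4-hydroxy-3-(4,4,5,5-tetramethyl-1,3,2-dioxaborolan-2-yl)phenyl]-7-methoxy-4H-chromen-4-one (boronate) | COc1ccc2c(c1)oc(cc2=O)-c1ccc(O)c(c1)B1OC(C)(C)C(C)(C)O1 | intermediate
13 | 7-hydroxy-8-[2-hydroxy-5-(7-methoxy-4-oxo-4H-chromen-2-yl)phenyl]-2-(4-methoxyphenyl)-4H-chromen-4-one (5,5''-dideoxyputraflavone) | COc1ccc(-c2cc(=O)c3ccc(O)c(-c4cc(-c5cc(=O)c6ccc(OC)cc6o5)ccc4O)c3o2)cc1 | intermediate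
14 | 4',7''-bis(trifluoroacetate) of 13 | COc1ccc(-c2cc(=O)c3ccc(OC(=O)C(F)(F)F)c(-c4cc(-c5cc(=O)c6ccc(OC)cc6o5)ccc4OC(=O)C(F)(F)F)c3o2)cc1 | intermediate
15 | 5,4',5'',7''-tetrakis(trifluoroacetate) of 16 | COc1ccc(-c2cc(=O)c3c(OC(=O)C(F)(F)F)cc(OC(=O)C(F)(F)F)c(-c4cc(-c5cc(=O)c6c(OC(=O)C(F)(F)F)cc(OC)cc6o5)ccc4OC(=O)C(F)(F)F)c3o2)cc1 | intermediate
16 | putraflavone, 5,7-dihydroxy-8-[2-hydroxy-5-(5-hydroxy-7-methoxy-4-oxo-4H-chromen-2-yl)phenyl]-2-(4-methoxyphenyl)-4H-chromen-4-one | COc1ccc(-c2cc(=O)c3c(O)cc(O)c(-c4cc(-c5cc(=O)c6c(O)cc(OC)cc6o5)ccc4O)c3o2)cc1 | target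

**Total step count:** 5. **Longest linear sequence:** 4 (steps 2, 3, 4, 5).

**Three steps most likely to fail**

Step 5 (the new method). The second ruthenation, on half 2, may be slow because its ring A carries an electron-withdrawing trifluoroacetoxy group. The oxidant may also attack the anisyl ring. The fallback uses only known chemistry and brings both C5 oxygens in from the start. It sets out from 2 and comes back at 16.
- Compound 2 is condensed with commercial 1-(2,6-dihydroxy-4-methoxyphenyl)ethan-1-one (BF3·OEt2, dioxane, rt). This ketone is symmetrical, so only one flavone can arise. The product is (E)-3-(3-bromo-4-hydroxyphenyl)-1-(2,6-dihydroxy-4-methoxyphenyl)prop-2-en-1-one F1.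
- I2 (cat.)/DMSO at 130 °C closes it to 3'-bromogenkwanin F2.
- Miyaura borylation (B2pin2, PdCl2(dppf), KOAc, dioxane) gives genkwanin 3'-pinacolboronate F3.
- Commercial acacetin is benzylated (BnBr, K2CO3, DMF, 80 °C) to 5,7-di-O-benzylacacetin F4.
- Like other 5,7-dialkoxyflavones, F4 is iodinated at C8 by NIS, giving 5,7-di-O-benzyl-8-iodoacacetin F5.
- Suzuki coupling of F3 with F5 (Pd(OAc)2, SPhos, K3PO4, dioxane/H2O) gives 5'',7''-di-O-benzylputraflavone F6.
- Hydrogenolysis (H2, Pd/C, THF/MeOH) gives 16.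

Step 4. The risks are slow borylation of the ortho-bromophenoxide, protodeboronation of 12, deiodination of 11, and poor solubility of the phenoxides at a tri-ortho-substituted junction. The fallback gives up the unprotected one-flask format for a protected, stepwise coupling with an isolated boronate. It sets out from 5 and 11 and comes back at 13.
- Compound 5 is benzylated (BnBr, K2CO3, DMF) to 2-[4-(benzyloxy)-3-bromophenyl]-7-methoxy-4H-chromen-4-one F7.
- F7 is borylated and isolated as 2-[4-(benzyloxy)-3-(4,4,5,5-tetramethyl-1,3,2-dioxaborolan-2-yl)phenyl]-7-methoxy-4H-chromen-4-one F8.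
- Compound 11 is benzylated in the same way to 7-(benzyloxy)-8-iodo-2-(4-methoxyphenyl)-4H-chromen-4-one F9.
- Suzuki coupling of F8 with F9 (Pd(OAc)2, SPhos, K3PO4, toluene/H2O, 100 °C) gives 4',7''-di-O-benzyl-5,5''-dideoxyputraflavone F10.
- H2 with Pd/C then frees 13.

Step 1. The free para-hydroxyl makes aldehyde 2 a weak electrophile, so the domino process may stall before the chalcone. The fallback masks the phenol and builds the flavone in separate stages. It sets out from 2 (with 1) and comes back at 5.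
- Compound 2 with MOMCl and iPr2NEt in CH2Cl2 gives 3-bromo-4-(methoxymethoxy)benzaldehyde F11.
- KOH/EtOH condensation with 1 gives (E)-3-[3-bromo-4-(methoxymethoxy)phenyl]-1-(2-hydroxy-4-methoxyphenyl)prop-2-en-1-one F12.
- I2 (cat.)/DMSO at 130 °C gives 2-[3-bromo-4-(methoxymethoxy)phenyl]-7-methoxy-4H-chromen-4-one F13.
- 3 M HCl in THF/H2O at 50 °C gives 5. Any acetal loss during the cyclisation leads to 5 directly.

**Further compounds**
F1 | step 5 | (E)-3-(3-bromo-4-hydroxyphenyl)-1-(2,6-dihydroxy-4-methoxyphenyl)prop-2-en-1-one | COc1cc(O)c(C(=O)/C=C/c2ccc(O)c(Br)c2)c(O)c1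
F2 | step 5 | 3'-bromogenkwanin, 2-(3-bromo-4-hydroxyphenyl)-5-hydroxy-7-methoxy-4H-chromen-4-one | COc1cc(O)c2c(c1)oc(cc2=O)-c1ccc(O)c(Br)c1
F3 | step 5 | genkwanin 3'-pinacolboronate | COc1cc(O)c2c(c1)oc(cc2=O)-c1ccc(O)c(c1)B1OC(C)(C)C(C)(C)O1
F4 | step 5 | 5,7-di-O-benzylacacetin, 5,7-bis(benzyloxy)-2-(4-methoxyphenyl)-4H-chromen-4-one | COc1ccc(cc1)-c1cc(=O)c2c(OCc3ccccc3)cc(OCc3ccccc3)cc2o1
F5 | step 5 | 5,7-di-O-benzyl-8-iodoacacetin | COc1ccc(cc1)-c1cc(=O)c2c(OCc3ccccc3)cc(OCc3ccccc3)c(I)c2o1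
F6 | step 5 | 5'',7''-di-O-benzylputraflavone | COc1ccc(-c2cc(=O)c3c(OCc7ccccc7)cc(OCc8ccccc8)c(-c4cc(-c5cc(=O)c6c(O)cc(OC)cc6o5)ccc4O)c3o2)cc1
F7 | step 4 | 2-[4-(benzyloxy)-3-bromophenyl]-7-methoxy-4H-chromen-4-one | COc1ccc2c(c1)oc(cc2=O)-c1ccc(OCc2ccccc2)c(Br)c1
F8 | step 4 | 2-[4-(benzyloxy)-3-(4,4,5,5-tetramethyl-1,3,2-dioxaborolan-2-yl)phenyl]-7-methoxy-4H-chromen-4-one | COc1ccc2c(c1)oc(cc2=O)-c1ccc(OCc2ccccc2)c(c1)B1OC(C)(C)C(C)(C)O1
F9 | step 4 | 7-(benzyloxy)-8-iodo-2-(4-methoxyphenyl)-4H-chromen-4-one | COc1ccc(cc1)-c1cc(=O)c2ccc(OCc3ccccc3)c(I)c2o1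
F10 | step 4 | 4',7''-di-O-benzyl-5,5''-dideoxyputraflavone | COc1ccc(-c2cc(=O)c3ccc(OCc7ccccc7)c(-c4cc(-c5cc(=O)c6ccc(OC)cc6o5)ccc4OCc8ccccc8)c3o2)cc1
F11 | step 1 | 3-bromo-4-(methoxymethoxy)benzaldehyde | COCOc1ccc(C=O)cc1Br
F12 | step 1 | (E)-3-[3-bromo-4-(methoxymethoxy)phenyl]-1-(2-hydroxy-4-methoxyphenyl)prop-2-en-1-one | COCOc1ccc(/C=C/C(=O)c2ccc(OC)cc2O)cc1Br
F13 | step 1 | 2-[3-bromo-4-(methoxymethoxy)phenyl]-7-methoxy-4H-chromen-4-one | COCOc1ccc(cc1Br)-c1cc(=O)c2ccc(OC)cc2o1
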